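## Retrosynthetic overview

1. Aryl–C1 bond: aryl bromide 1 and undec-10-enal 2 (Grignard reagent 3, carbinol 4, dehydration) give the (E)-styrene 5. The benzene ring is bought; no ring is formed anywhere in the route.
2. C2–O bond and C2 stereocentre: a new enantioselective anti-Markovnikov hydroacetoxylation of 5 gives the homobenzylic acetate 6.
3. C10=C11 bond: cross-metathesis of 6 with but-3-en-2-one 7 gives enone 8. C12 stereocentre: CBS reduction (9), then acetylation (10).
4. Aryl–CO2H bond: Vilsmeier–Haack formylation ortho to the chain (11), then Pinnick oxidation (12).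
5. End game: alkene hydrogenation (13) and benzyl ether hydrogenolysis give the target 14.

Assumption: the sense of induction of the pyrrolidine catalyst in the fallback to step 2 is taken as written ((2S,5S)-2,5-diphenylpyrrolidine gives the 2S series); if it is the opposite, the mirror-image catalyst is used. The sense of induction of the chiral anion in step 2 is not assigned in advance.

## Route

Step 1
Reactants: 1 1,3-bis(benzyloxy)-5-bromobenzene; 2 undec-10-enal
Product: 5 1,3-bis(benzyloxy)-5-[(1E)-undeca-1,10-dien-1-yl]benzene, via aryl Grignard reagent 3 (not isolated), via benzylic carbinol 4 (not isolated)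
Conditions: Mg, THF, 50 °C; then 2, 0 °C to rt; aq. NH4Cl; then p-TsOH·H2O (5 mol%), toluene, 110 °C, Dean–Stark
Reagents that add atoms: none
Why: Grignard addition to the aldehyde followed by acid-catalysed E1 dehydration of the benzylic carbinol (the classical entry to 5-alkenylresorcinol ethers) can only give the conjugated alkene and gives its more stable E isomer; the racemic carbinol centre is erased in the same operation.

Step 2
Reactants: 5 1,3-bis(benzyloxy)-5-[(1E)-undeca-1,10-dien-1-yl]benzene
Product: 6 (2S)-1-[3,5-bis(benzyloxy)phenyl]undec-10-en-2-yl acetate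
Conditions: 9-mesityl-3,6-di-tert-butyl-10-phenylacridinium IDPi salt (5 mol%; anion enantiomer chosen for the 2S acetate), 2-phenylmalononitrile (50 mol%), AcOH (10 equiv), CH2Cl2–PhCF3 (1:1), 450 nm LEDs, –40 °C
Reagents that add atoms: acetic acid, CC(=O)O
Why: Proposed new method: asymmetric counteranion-directed photoredox catalysis applied to an intermolecular anti-Markovnikov hydroacyloxylation — the excited acridinium oxidises the electron-rich styrene to its radical cation, which in the low-polarity medium stays paired with the confined chiral imidodiphosphorimidate (IDPi) anion; acetic acid attacks the β-carbon (C2) on the face left open by the anion and so sets C2 as S; the anion takes the proton; the benzylic C1 radical is quenched by hydrogen-atom transfer from 2-phenylmalononitrile, whose radical reoxidises the acridine radical and closes both cycles (the remote terminal alkene is too electron-poor to be oxidised, and a C–H donor is used instead of a thiol to avoid thiol–ene addition); the closest known reaction types are the racemic acridinium-photoredox anti-Markovnikov addition of carboxylic acids to β-alkylstyrenes and chiral-anion-controlled radical-cation cycloadditions of styrenes, which have not yet been merged for an intermolecular C–O bond formation.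

Step 3
Reactants: 6 (2S)-1-[3,5-bis(benzyloxy)phenyl]undec-10-en-2-yl acetate; 7 but-3-en-2-one
Product: 8 (2S,10E)-1-[3,5-bis(benzyloxy)phenyl]-12-oxotridec-10-en-2-yl acetate
Conditions: 7 (4 equiv), second-generation Hoveyda–Grubbs catalyst (3 mol%), CH2Cl2, 40 °C
Reagents that add atoms: none
Why: Olefin cross-metathesis between a terminal alkene and an electron-poor vinyl ketone is selective for the cross product and for the E-enone; no stereocentre is touched.

Step 4
Reactants: 8 (2S,10E)-1-[3,5-bis(benzyloxy)phenyl]-12-oxotridec-10-en-2-yl acetate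
Product: 10 (2S,10E,12R)-1-[3,5-bis(benzyloxy)phenyl]tridec-10-ene-2,12-diyl diacetate, via allylic alcohol 9 (not isolated)
Conditions: (S)-2-methyl-CBS-oxazaborolidine (15 mol%), catecholborane (1.8 equiv), toluene, –78 °C; MeOH, aq. work-up; then Ac2O, Et3N, DMAP (10 mol%), CH2Cl2, rt
Reagents that add atoms: acetic anhydride, CC(=O)OC(C)=O
Why: Corey–Bakshi–Shibata reduction: the enone binds with the alkenyl group as the large and the methyl as the small substituent, so the (S)-oxazaborolidine delivers hydride to give the 12R allylic alcohol (catalyst control, C2 is too remote to interfere, catecholborane at low temperature avoids 1,4-reduction), and the crude alcohol is esterified by DMAP-catalysed acylation.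

Step 5
Reactants: 10 (2S,10E,12R)-1-[3,5-bis(benzyloxy)phenyl]tridec-10-ene-2,12-diyl diacetate
Product: 11 (2S,10E,12R)-1-[3,5-bis(benzyloxy)-2-formylphenyl]tridec-10-ene-2,12-diyl diacetate
Conditions: POCl3 (1.5 equiv), DMF, 0 °C to rt; then ice-water
Reagents that add atoms: N,N-dimethylformamide, CN(C)C=O; water, O
Why: Vilsmeier–Haack formylation (electrophilic aromatic substitution) goes to the ring position ortho to the alkyl chain and para to one benzyloxy group, as in 5-alkylresorcinol diethers, because the position between the two benzyloxy groups is the more hindered one; the two chain-flanked positions are equivalent.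

Step 6
Reactants: 11 (2S,10E,12R)-1-[3,5-bis(benzyloxy)-2-formylphenyl]tridec-10-ene-2,12-diyl diacetate
Product: 12 2-[(2S,10E,12R)-2,12-diacetoxytridec-10-en-1-yl]-4,6-bis(benzyloxy)benzoic acid
Conditions: NaClO2, NaH2PO4, 2-methyl-2-butene (20 equiv), t-BuOH–H2O, rt
Reagents that add atoms: sodium chlorite, [Na+].[O-]Cl=O
Why: Pinnick (Lindgren) oxidation converts the hindered electron-rich benzaldehyde to the acid under buffered conditions, with 2-methyl-2-butene trapping hypochlorous acid before it can reach the alkene or the ring.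

Step 7
Reactants: 12 2-[(2S,10E,12R)-2,12-diacetoxytridec-10-en-1-yl]-4,6-bis(benzyloxy)benzoic acid
Product: 14 2-[(2S,12R)-2,12-diacetoxytridecyl]-4,6-dihydroxybenzoic acid, via saturated dibenzyl acid 13 (not isolated)
Conditions: H2 (1 atm), PtO2 (5 mol%), EtOAc, rt; then Pd/C (10 wt%), EtOH, H2 (1 atm), rt
Reagents that add atoms: none
Why: Heterogeneous hydrogenation: platinum saturates the C10=C11 alkene with little allylic C–O hydrogenolysis, then palladium on carbon cleaves the two benzyl ethers by hydrogenolysis; esters, acid and both stereocentres are untouched.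

## Compound list

1 | 1,3-bis(benzyloxy)-5-bromobenzene | Brc1cc(OCc2ccccc2)cc(OCc2ccccc2)c1 | starting material
2 | undec-10-enal | C=CCCCCCCCCC=O | starting material
3 | [3,5-bis(benzyloxy)phenyl]magnesium bromide | Br[Mg]c1cc(OCc2ccccc2)cc(OCc2ccccc2)c1 | intermediate (not isolated)
4 | 1-[3,5-bis(benzyloxy)phenyl]undec-10-en-1-ol (racemic; centre removed in the same step) | OC(CCCCCCCCC=C)c1cc(OCc2ccccc2)cc(OCc2ccccc2)c1 | intermediate (not isolated)
5 | 1,3-bis(benzyloxy)-5-[(1E)-undeca-1,10-dien-1-yl]benzene | C=CCCCCCCC/C=C/c1cc(OCc2ccccc2)cc(OCc2ccccc2)c1 | intermediate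
6 | (2S)-1-[3,5-bis(benzyloxy)phenyl]undec-10-en-2-yl acetate | CC(=O)O[C@@H](CCCCCCCC=C)Cc1cc(OCc2ccccc2)cc(OCc2ccccc2)c1 | intermediate
7 | but-3-en-2-one | CC(=O)C=C | starting material
8 | (2S,10E)-1-[3,5-bis(benzyloxy)phenyl]-12-oxotridec-10-en-2-yl acetate | CC(=O)O[C@@H](CCCCCCC/C=C/C(C)=O)Cc1cc(OCc2ccccc2)cc(OCc2ccccc2)c1 | intermediate
9 | (2S,10E,12R)-1-[3,5-bis(benzyloxy)phenyl]-12-hydroxytridec-10-en-2-yl acetate | CC(=O)O[C@@H](CCCCCCC/C=C/[C@@H](C)O)Cc1cc(OCc2ccccc2)cc(OCc2ccccc2)c1 | intermediate (not isolated)
10 | (2S,10E,12R)-1-[3,5-bis(benzyloxy)phenyl]tridec-10-ene-2,12-diyl diacetate | CC(=O)O[C@@H](CCCCCCC/C=C/[C@@H](C)OC(C)=O)Cc1cc(OCc2ccccc2)cc(OCc2ccccc2)c1 | intermediate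
11 | (2S,10E,12R)-1-[3,5-bis(benzyloxy)-2-formylphenyl]tridec-10-ene-2,12-diyl diacetate | CC(=O)O[C@@H](CCCCCCC/C=C/[C@@H](C)OC(C)=O)Cc1cc(OCc2ccccc2)cc(OCc2ccccc2)c1C=O | intermediate
12 | 2-[(2S,10E,12R)-2,12-diacetoxytridec-10-en-1-yl]-4,6-bis(benzyloxy)benzoic acid | CC(=O)O[C@@H](CCCCCCC/C=C/[C@@H](C)OC(C)=O)Cc1cc(OCc2ccccc2)cc(OCc2ccccc2)c1C(=O)O | intermediate
13 | 2-[(2S,12R)-2,12-diacetoxytridecyl]-4,6-bis(benzyloxy)benzoic acid | CC(=O)O[C@@H](CCCCCCCCC[C@@H](C)OC(C)=O)Cc1cc(OCc2ccccc2)cc(OCc2ccccc2)c1C(=O)O | intermediate (not isolated)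
14 | 2-[(2S,12R)-2,12-diacetoxytridecyl]-4,6-dihydroxybenzoic acid | CC(=O)O[C@@H](CCCCCCCCC[C@@H](C)OC(C)=O)Cc1cc(O)cc(O)c1C(=O)O | target

## Step count and risks

Total step count: 7. Longest linear sequence: 7 steps (1 and 2 to 14).

Steps most likely to fail:

Step 2 (new reaction: the enantioselectivity may be low if acetic acid adds outside the chiral ion pair). Fallback, known chemistry; it sets out from 2 and comes back at 6. Undec-10-enal 2 is α-chlorinated by enamine catalysis (NCS, (2S,5S)-2,5-diphenylpyrrolidine 10 mol%, CH2Cl2) to (2R)-2-chloroundec-10-enal F1. F1 is reduced in the same flask (NaBH4, MeOH, 0 °C) to (2R)-2-chloroundec-10-en-1-ol F2 and closed with KOH to (2S)-2-(non-8-en-1-yl)oxirane F3, with inversion at C2. Grignard reagent 3 with CuI (10 mol%) opens F3 at its CH2 group to bromomagnesium (2S)-1-[3,5-bis(benzyloxy)phenyl]undec-10-en-2-olate F4, which Ac2O acetylates in the flask to 6. This replaces steps 1 and 2 by two steps.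

Step 4 (the ee of an open-chain methyl enone is only about 90%, and the C12 epimer cannot be separated later). Fallback; it sets out from 8 and comes back at 10. Luche reduction (NaBH4, CeCl3·7H2O, MeOH) gives the C12-epimeric alcohol (2S,10E,12RS)-1-[3,5-bis(benzyloxy)phenyl]-12-hydroxytridec-10-en-2-yl acetate F5. Candida antarctica lipase B with vinyl acetate acetylates only the 12R epimer and gives 10 directly. The unreacted 12S alcohol is separated, oxidised back to 8 with MnO2 and recycled. The same enzyme step can also polish material from step 4 if the sequence is stopped at 9.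

Step 7 (allylic acetate: C–O hydrogenolysis or double-bond migration on the metal would lose or scramble C12). Fallback; it sets out from 12 and comes back at 13. The alkene is reduced without a metal by diimide (2-nitrobenzenesulfonohydrazide, Et3N, CH2Cl2, rt), which cannot cleave or isomerise the allylic acetate, to give 13. Pd/C and H2 then remove the benzyl groups as in step 7.

## Further compounds

F1 | step 2 | (2R)-2-chloroundec-10-enal | C=CCCCCCCC[C@@H](Cl)C=O
F2 | step 2 | (2R)-2-chloroundec-10-en-1-ol | C=CCCCCCCC[C@@H](Cl)CO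
F3 | step 2 | (2S)-2-(non-8-en-1-yl)oxirane | C=CCCCCCCC[C@H]1CO1
F4 | step 2 | bromomagnesium (2S)-1-[3,5-bis(benzyloxy)phenyl]undec-10-en-2-olate | Br[Mg]O[C@@H](CCCCCCCC=C)Cc1cc(OCc2ccccc2)cc(OCc2ccccc2)c1
F5 | step 4 | (2S,10E,12RS)-1-[3,5-bis(benzyloxy)phenyl]-12-hydroxytridec-10-en-2-yl acetate | CC(=O)O[C@@H](CCCCCCC/C=C/C(C)O)Cc1cc(OCc2ccccc2)cc(OCc2ccccc2)c1
F0 | step 7 | none | none
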